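**Retrosynthetic overview**
1. The 14-membered carbocycle is closed last, at C1–C2, by an intramolecular chromium-mediated 2-(alkoxycarbonyl)allylation that also creates the α-methylene group and both C1 and C2.
2. The cis-oxolane comes from a Ni/Cr alkenyl–aldehyde union at C7–C8 (west alkenyl bromide + east lactol), then SN2 etherification C4–O–C7 with inversion at C7.
3. The ε-lactone with C11 and C12 comes from a Shi epoxide by a one-flask semipinacol/Baeyer–Villiger double ring expansion (cyclopentenol → cyclohexenone → oxepinone); this is the key step.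
4. West half: propargyl bromide, 2,3-dibromopropene, cyclopent-3-enone, MeMgBr, CH2O. East half: (S)-2-methylglycidol, 1,3-dithiane, acetic acid.
5. Ring order: cyclopentene → cyclohexenone → oxepinone (west); oxolanone (east) → oxolane → 14-membered ring.

Assumption: cembrane numbering is used for atom labels (C1 carries the acrylate unit, C2 and C11 are the carbinols, C4/C7 the oxolane carbons, C12 the lactone carbon, C16 the lactone carbonyl, C17/C19 the methylene carbons); cyclopent-3-en-1-one and (S)-2-methylglycidol are bought.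

**Step 1**
Reactants: 1 3-bromoprop-1-yne; 2 2,3-dibromoprop-1-ene
Product: 4 2-bromohex-1-en-5-yne, via propargylmagnesium bromide 3 (not isolated)
Conditions: Mg, HgCl2 (1 mol %), Et2O, 0 °C; then 2, −20 °C → rt
Reagents that add atoms: none
Why: Grignard coupling of the propargyl/allenyl magnesium reagent with the allylic (not the vinylic) C–Br bond of 2 gives the 1,5-enyne; no stereocenter is formed.

**Step 2**
Reactants: 4 2-bromohex-1-en-5-yne; 5 cyclopent-3-en-1-one
Product: 7 1-(5-bromohex-5-en-1-yn-1-yl)cyclopent-3-en-1-ol, via alkynylmagnesium bromide 6 (not isolated)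
Conditions: EtMgBr, THF, 0 → 40 °C; then LaCl3·2LiCl (0.3 equiv), 5, 0 °C; H2O
Reagents that add atoms: none
Why: 1,2-addition of the weakly basic alkynyl Grignard reagent to the ketone, with LaCl3·2LiCl suppressing enolisation of the β,γ-unsaturated ketone; the alkenyl bromide is inert and the symmetric carbinol carbon is not a stereocenter.

**Step 3**
Reactants: 7 1-(5-bromohex-5-en-1-yn-1-yl)cyclopent-3-en-1-ol
Product: 8 1-[(2E)-6-bromohepta-2,6-dien-2-yl]cyclopent-3-en-1-ol
Conditions: MeMgBr (4 equiv), CuI (10 mol %), THF/PhMe, 0 → 70 °C; H2O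
Reagents that add atoms: methylmagnesium bromide, C[Mg]Br
Why: alkoxide-directed anti-carbomagnesiation of a propargylic alcohol (Duboudin–Fallis) puts the methyl group on the alkyne carbon next to the carbinol and holds magnesium cis to it in a five-membered chelate, so protonolysis gives the (E)-trisubstituted alkene (C10 trans to the carbinol).

**Step 4**
Reactants: 8 1-[(2E)-6-bromohepta-2,6-dien-2-yl]cyclopent-3-en-1-ol
Product: 9 1-[(2R,3S)-3-(3-bromobut-3-en-1-yl)-2-methyloxiran-2-yl]cyclopent-3-en-1-ol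
Conditions: 1,2:4,5-di-O-isopropylidene-β-L-erythro-2,3-hexodiulo-2,6-pyranose (ent-Shi ketone, 0.3 equiv), KHSO5 (as Oxone), K2CO3, Bu4NHSO4, MeCN/CH2(OMe)2, aq Na2B4O7 (pH 10.5), 0 °C
Reagents that add atoms: potassium peroxymonosulfate, [K+].[O-]S(=O)(=O)OO
Why: Shi asymmetric epoxidation through the spiro dioxirane transition state; the L-series ketone attacks the electron-rich (E)-trisubstituted alkene on the face that gives the (2R,3S)-epoxide (this sets C11 as S), while the cis ring alkene and the 2-bromoalkene react much more slowly.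

**Step 5**
Reactants: 9 1-[(2R,3S)-3-(3-bromobut-3-en-1-yl)-2-methyloxiran-2-yl]cyclopent-3-en-1-ol
Product: 11 (7S)-7-[(1S)-4-bromo-1-(trimethylsilyloxy)pent-4-en-1-yl]-7-methyl-6,7-dihydrooxepin-2(3H)-one, via silyloxy ketone 10 (not isolated)
Conditions: Me3SiOOSiMe3 (3 equiv), Me3SiOTf (0.2 equiv), CH2Cl2, −40 → 0 °C; Et3N, pH 7 buffer
Reagents that add atoms: bis(trimethylsilyl) peroxide, C[Si](C)(C)OO[Si](C)(C)C
Why: Proposed new method: a one-flask, silyl-triflate-relayed double 1,2-shift (semipinacol, then Baeyer–Villiger) not yet described for 2,3-epoxy alcohols, in which Me3SiOTf silylates the epoxide oxygen, the tertiary C12–O bond ionises and a ring CH2 of the symmetric cyclopentenol migrates antiperiplanar to it with inversion at C12 (five- to six-membered ring, C11–O untouched and left silyl-protected in 10), the released TfOH regenerates Me3SiOTf from the silyl peroxide, which then adds to the non-conjugated ketone so that the Criegee adduct shifts the more substituted C12 to oxygen with retention (six- to seven-membered lactone) without epoxidising either alkene; the closest known chemistry is the Suzuki–Tsuchihashi/Tu semipinacol rearrangement of 2,3-epoxy alcohols combined with the Noyori Me3SiOOSiMe3/Me3SiOTf Baeyer–Villiger oxidation.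

**Step 6**
Reactants: 12 (S)-2-methylglycidol; 13 1,3-dithiane
Product: 15 (2R)-3-(1,3-dithian-2-yl)-2-methylpropane-1,2-diol, via 2-lithio-1,3-dithiane 14 (not isolated)
Conditions: n-BuLi (2.2 equiv), THF, −30 °C; then 12, DMPU, −30 → 0 °C; H2O
Reagents that add atoms: none
Why: Corey–Seebach SN2 opening of the 2,2-disubstituted epoxide at its CH2 installs C2 as a masked aldehyde; the C4–O bond is not broken, so the configuration of 12 is carried over.

**Step 7**
Reactants: 15 (2R)-3-(1,3-dithian-2-yl)-2-methylpropane-1,2-diol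
Product: 17 2-{[(2R)-2-methyloxiran-2-yl]methyl}-1,3-dithiane, via primary tosylate 16 (not isolated)
Conditions: NaH (2.2 equiv), 1-(p-toluenesulfonyl)imidazole, THF, 0 °C → rt; H2O
Reagents that add atoms: none
Why: selective sulfonylation of the primary hydroxyl followed by intramolecular Williamson closure by the tertiary alkoxide; C4–O is again untouched.

**Step 8**
Reactants: 17 2-{[(2R)-2-methyloxiran-2-yl]methyl}-1,3-dithiane; 18 acetic acid
Product: 21 (5S)-5-(1,3-dithian-2-ylmethyl)-5-methyloxolan-2-one, via dilithium acetate dianion 19 (not isolated), via hydroxy acid 20 (not isolated)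
Conditions: LiN(i-Pr)2 (2.1 equiv), THF, 0 °C; then 17, 45 °C; aq HCl; then TsOH (cat.), PhMe, rt
Reagents that add atoms: none
Why: epoxide opening at CH2 by the acetic acid dianion (Creger) and acid-catalysed lactonisation give the γ-lactone whose ring oxygen is the original C4 oxygen, so C4 keeps its configuration.

**Step 9**
Reactants: 21 (5S)-5-(1,3-dithian-2-ylmethyl)-5-methyloxolan-2-one
Product: 22 (5S)-5-(1,3-dithian-2-ylmethyl)-5-methyloxolan-2-ol (anomer mixture)
Conditions: i-Bu2AlH (1.1 equiv), CH2Cl2, −78 °C; aq potassium sodium tartrate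
Reagents that add atoms: none
Why: partial reduction of a lactone at −78 °C stops at the aluminium hemiacetal, which gives the lactol on hydrolysis; the dithiane is inert.

**Step 10**
Reactants: 11 silyloxy bromoalkenyl oxepinone; 22 east lactol
Product: 23 (7S)-7-[(1S,5S,8S)-9-(1,3-dithian-2-yl)-5,8-dihydroxy-8-methyl-4-methylidene-1-(trimethylsilyloxy)nonyl]-7-methyl-6,7-dihydrooxepin-2(3H)-one
Conditions: CrCl2 (4 equiv), NiCl2 (2 mol %), Kishi oxazoline–sulfonamide ligand (Re-face-selective enantiomer), Et3N, MeCN/THF, rt; H2O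
Reagents that add atoms: none
Why: Nozaki–Hiyama–Kishi coupling, in which the alkenylchromium formed from the 2-bromoalkene adds only to the open hydroxy-aldehyde form of 22 (not to the lactone or silyl ether) and the sulfonamide-bound chromium delivers it to the Re face, giving the (S)-carbinol at C7.

**Step 11**
Reactants: 23 west–east diol
Product: 25 (7S)-7-[(1S)-4-{(2R,5S)-5-(1,3-dithian-2-ylmethyl)-5-methyloxolan-2-yl}-1-(trimethylsilyloxy)pent-4-en-1-yl]-7-methyl-6,7-dihydrooxepin-2(3H)-one, via allylic mesylate 24 (not isolated)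
Conditions: MsCl (1.05 equiv), Et3N, CH2Cl2, −40 → 25 °C
Reagents that add atoms: none
Why: selective mesylation of the only unhindered (secondary allylic) hydroxyl and 5-exo-tet Williamson etherification by the tertiary C4 hydroxyl; SN2 inversion turns (7S) into (7R) and gives the 2,5-cis-oxolane, with the C11 oxygen silyl-protected so it cannot compete.

**Step 12**
Reactants: 25 oxolane oxepinone
Product: 27 (7S)-7-[(1S)-4-{(2R,5S)-5-(1,3-dithian-2-ylmethyl)-5-methyloxolan-2-yl}-1-(trimethylsilyloxy)pent-4-en-1-yl]-3-(hydroxymethyl)-7-methyl-6,7-dihydrooxepin-2(5H)-one, via deconjugated hydroxymethyl lactone 26 (not isolated)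
Conditions: LiN(i-Pr)2 (1.1 equiv), THF, −78 °C; CH2O (monomeric, THF), −78 °C; AcOH; then DBU (0.2 equiv), rt
Reagents that add atoms: formaldehyde, C=O
Why: the lithium dienolate of the β,γ-unsaturated lactone undergoes aldol addition to formaldehyde at the α-carbon and DBU then moves the double bond into conjugation, giving the Baylis–Hillman-type allylic alcohol; the transient C15 stereocenter of 26 is erased.

**Step 13**
Reactants: 27 hydroxymethyl oxepinone
Product: 28 (7S)-3-(bromomethyl)-7-[(1S)-4-{(2R,5S)-5-(1,3-dithian-2-ylmethyl)-5-methyloxolan-2-yl}-1-(trimethylsilyloxy)pent-4-en-1-yl]-7-methyl-6,7-dihydrooxepin-2(5H)-one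
Conditions: CBr4, PPh3, 2,6-lutidine, CH2Cl2, 0 °C
Reagents that add atoms: carbon tetrabromide, BrC(Br)(Br)Br
Why: Appel bromination of the only free (primary allylic) hydroxyl; the hindered silyl ether, dithiane and lactone are untouched.

**Step 14**
Reactants: 28 bromomethyl oxepinone
Product: 29 (7S)-3-(bromomethyl)-7-[(1S)-1-hydroxy-4-{(2R,5S)-5-methyl-5-(2-oxoethyl)oxolan-2-yl}pent-4-en-1-yl]-7-methyl-6,7-dihydrooxepin-2(5H)-one
Conditions: PhI(OCOCF3)2 (1.5 equiv), MeCN/H2O (9:1), 0 °C → rt; NaHCO3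
Reagents that add atoms: water, O
Why: oxidative dethioacetalisation (Stork–Zhao) with the trivalent iodine reagent unmasks the C2 aldehyde within minutes, faster than any alkene oxidation, and the CF3CO2H released in wet MeCN hydrolyses the trimethylsilyl ether.

**Step 15**
Reactants: 29 bromo aldehyde
Product: 30 target CNP0289823.1
Conditions: CrCl2 (8 equiv), Kishi oxazoline–sulfonamide ligand (Re-face-selective enantiomer), Et3N, THF (1 mM, syringe pump), rt; pH 7 buffer
Reagents that add atoms: none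
Why: intramolecular Nozaki–Hiyama allylation in which the 2-(alkoxycarbonyl)allylchromium adds through C1 to the aldehyde via a chair Zimmerman–Traxler transition state; the ring-locked alkene geometry (C14 trans to C17) enforces the anti C1/C2 relationship, the ligand directs Re-face attack to give (1R,2S), and the exocyclic methylene is formed while the hindered tertiary-alkyl lactone does not translactonise under neutral conditions.

**Compound list**
1 | 3-bromoprop-1-yne (propargyl bromide) | C#CCBr | starting material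
2 | 2,3-dibromoprop-1-ene | C=C(Br)CBr | starting material
3 | prop-2-yn-1-ylmagnesium bromide | C#CC[Mg]Br | intermediate (not isolated)
4 | 2-bromohex-1-en-5-yne | C=C(Br)CCC#C | intermediate
5 | cyclopent-3-en-1-one | O=C1CC=CC1 | starting material
6 | (5-bromohex-5-en-1-yn-1-yl)magnesium bromide | C=C(Br)CCC#C[Mg]Br | intermediate (not isolated)
7 | 1-(5-bromohex-5-en-1-yn-1-yl)cyclopent-3-en-1-ol | OC1(CC=CC1)C#CCCC(Br)=C | intermediate
8 | 1-[(2E)-6-bromohepta-2,6-dien-2-yl]cyclopent-3-en-1-ol | OC1(CC=CC1)/C(C)=C/CCC(Br)=C | intermediate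
9 | 1-[(2R,3S)-3-(3-bromobut-3-en-1-yl)-2-methyloxiran-2-yl]cyclopent-3-en-1-ol | C[C@]1(O[C@H]1CCC(Br)=C)C1(O)CC=CC1 | intermediate
10 | (2S)-2-[(1S)-4-bromo-1-(trimethylsilyloxy)pent-4-en-1-yl]-2-methylcyclohex-4-en-1-one | C[C@]1(CC=CCC1=O)[C@@H](O[Si](C)(C)C)CCC(Br)=C | intermediate (not isolated)
11 | (7S)-7-[(1S)-4-bromo-1-(trimethylsilyloxy)pent-4-en-1-yl]-7-methyl-6,7-dihydrooxepin-2(3H)-one | C[C@@]1(OC(=O)CC=CC1)[C@@H](O[Si](C)(C)C)CCC(Br)=C | intermediate
12 | [(2S)-2-methyloxiran-2-yl]methanol ((S)-2-methylglycidol) | C[C@]1(CO)CO1 | starting material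
13 | 1,3-dithiane | C1CSCSC1 | starting material
14 | 2-lithio-1,3-dithiane | [Li]C1SCCCS1 | intermediate (not isolated)
15 | (2R)-3-(1,3-dithian-2-yl)-2-methylpropane-1,2-diol | C[C@](O)(CO)CC1SCCCS1 | intermediate
16 | (2R)-3-(1,3-dithian-2-yl)-2-hydroxy-2-methylpropyl 4-methylbenzenesulfonate | Cc1ccc(cc1)S(=O)(=O)OC[C@](C)(O)CC1SCCCS1 | intermediate (not isolated)
17 | 2-{[(2R)-2-methyloxiran-2-yl]methyl}-1,3-dithiane | C[C@@]1(CC2SCCCS2)CO1 | intermediate
18 | acetic acid | CC(=O)O | starting material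
19 | dilithium acetate dianion (lithium 2-lithioacetate) | [Li]CC(=O)O[Li] | intermediate (not isolated)
20 | (4S)-5-(1,3-dithian-2-yl)-4-hydroxy-4-methylpentanoic acid | C[C@](O)(CCC(=O)O)CC1SCCCS1 | intermediate (not isolated)
21 | (5S)-5-(1,3-dithian-2-ylmethyl)-5-methyloxolan-2-one | C[C@@]1(CC2SCCCS2)CCC(=O)O1 | intermediate
22 | (5S)-5-(1,3-dithian-2-ylmethyl)-5-methyloxolan-2-ol (anomer mixture) | C[C@@]1(CC2SCCCS2)CCC(O)O1 | intermediate
23 | (7S)-7-[(1S,5S,8S)-9-(1,3-dithian-2-yl)-5,8-dihydroxy-8-methyl-4-methylidene-1-(trimethylsilyloxy)nonyl]-7-methyl-6,7-dihydrooxepin-2(3H)-one | C[C@@]1(OC(=O)CC=CC1)[C@@H](O[Si](C)(C)C)CCC(=C)[C@@H](O)CC[C@](C)(O)CC1SCCCS1 | intermediate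
24 | 5'-O-methanesulfonate of 23 | C[C@@]1(OC(=O)CC=CC1)[C@@H](O[Si](C)(C)C)CCC(=C)[C@@H](OS(C)(=O)=O)CC[C@](C)(O)CC1SCCCS1 | intermediate (not isolated)
25 | (7S)-7-[(1S)-4-{(2R,5S)-5-(1,3-dithian-2-ylmethyl)-5-methyloxolan-2-yl}-1-(trimethylsilyloxy)pent-4-en-1-yl]-7-methyl-6,7-dihydrooxepin-2(3H)-one | C[C@@]1(OC(=O)CC=CC1)[C@@H](O[Si](C)(C)C)CCC(=C)[C@H]1CC[C@@](C)(CC2SCCCS2)O1 | intermediate
26 | 3-(hydroxymethyl) derivative of 25 (C3 epimers, alkene still at C4=C5) | C[C@@]1(OC(=O)C(CO)C=CC1)[C@@H](O[Si](C)(C)C)CCC(=C)[C@H]1CC[C@@](C)(CC2SCCCS2)O1 | intermediate (not isolated)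
27 | (7S)-7-[(1S)-4-{(2R,5S)-5-(1,3-dithian-2-ylmethyl)-5-methyloxolan-2-yl}-1-(trimethylsilyloxy)pent-4-en-1-yl]-3-(hydroxymethyl)-7-methyl-6,7-dihydrooxepin-2(5H)-one | C[C@@]1(OC(=O)C(CO)=CCC1)[C@@H](O[Si](C)(C)C)CCC(=C)[C@H]1CC[C@@](C)(CC2SCCCS2)O1 | intermediate
28 | (7S)-3-(bromomethyl)-7-[(1S)-4-{(2R,5S)-5-(1,3-dithian-2-ylmethyl)-5-methyloxolan-2-yl}-1-(trimethylsilyloxy)pent-4-en-1-yl]-7-methyl-6,7-dihydrooxepin-2(5H)-one | C[C@@]1(OC(=O)C(CBr)=CCC1)[C@@H](O[Si](C)(C)C)CCC(=C)[C@H]1CC[C@@](C)(CC2SCCCS2)O1 | intermediate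
29 | (7S)-3-(bromomethyl)-7-[(1S)-1-hydroxy-4-{(2R,5S)-5-methyl-5-(2-oxoethyl)oxolan-2-yl}pent-4-en-1-yl]-7-methyl-6,7-dihydrooxepin-2(5H)-one | C[C@@]1(OC(=O)C(CBr)=CCC1)[C@@H](O)CCC(=C)[C@H]1CC[C@@](C)(CC=O)O1 | intermediate
30 | CNP0289823.1 [(1R,2S,4S,7R,11S,12S)-4,7-epoxy-2,11-dihydroxycembra-8(19),15(17)-dien-16,12-olide] | C=C1C(=O)O[C@@]2(C)CC[C@H]1[C@@H](O)C[C@]1(C)CC[C@@H](O1)C(=C)CC[C@@H]2O | target

**Step count:** 15 steps in total; longest linear sequence 11 steps (steps 1–5, then 10–15).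

**Three steps most likely to fail**

Step 5 (the proposed tandem): the two shifts may not relay cleanly in one flask, or the Baeyer–Villiger stage may be slow. The fallback sets out from 9 and comes back at 11. ZnBr2 in CH2Cl2 carries out the known semipinacol ring expansion of the 2,3-epoxy alcohol and the β-hydroxy ketone (2S)-2-[(1S)-4-bromo-1-hydroxypent-4-en-1-yl]-2-methylcyclohex-4-en-1-one F1 is isolated. F1 is then oxidised in a separate flask under the known alkene-tolerant Me3SiOOSiMe3/Me3SiOTf Baeyer–Villiger conditions, which also silylate the carbinol, to give 11.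

Step 10 (ligand-controlled Ni/Cr coupling on a lactol): face selectivity at C7 may be low with the masked aldehyde. The fallback sets out from 11 and 22 and comes back at 23. Ligand-free coupling (CrCl2, NiCl2 cat., DMSO) gives the alcohol as a mixture at C7, the C5'-epimeric mixture of 23 F2. MnO2 oxidises only the allylic carbinol to the enone (7S)-7-[(1S,8S)-9-(1,3-dithian-2-yl)-8-hydroxy-8-methyl-4-methylidene-5-oxo-1-(trimethylsilyloxy)nonyl]-7-methyl-6,7-dihydrooxepin-2(3H)-one F3. Reduction with (R)-2-methyl-CBS-oxazaborolidine and catecholborane then sets (7S) under reagent control and returns 23.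

Step 15 (macrocyclisation): the chromium reagent may give oligomers, the wrong aldehyde face, or lactone migration to the γ-lactone. The fallback sets out from 27 and comes back at 30. PhI(OCOCF3)2 in wet MeCN converts 27 directly into the hydroxymethyl aldehyde (7S)-3-(hydroxymethyl)-7-[(1S)-1-hydroxy-4-{(2R,5S)-5-methyl-5-(2-oxoethyl)oxolan-2-yl}pent-4-en-1-yl]-7-methyl-6,7-dihydrooxepin-2(5H)-one F4. Pd(PPh3)4 (cat.) with Et3B in THF at high dilution (Tamaru umpolung of the allylic alcohol through a π-allylpalladium to an allylborane) then closes the ring through the same closed chair transition state, without the allylic bromide or stoichiometric chromium.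

**Further compounds**
F1 | step 5 | (2S)-2-[(1S)-4-bromo-1-hydroxypent-4-en-1-yl]-2-methylcyclohex-4-en-1-one | C[C@]1(CC=CCC1=O)[C@@H](O)CCC(Br)=C
F2 | step 10 | C5'-epimeric mixture of 23 | C[C@@]1(OC(=O)CC=CC1)[C@@H](O[Si](C)(C)C)CCC(=C)C(O)CC[C@](C)(O)CC1SCCCS1
F3 | step 10 | (7S)-7-[(1S,8S)-9-(1,3-dithian-2-yl)-8-hydroxy-8-methyl-4-methylidene-5-oxo-1-(trimethylsilyloxy)nonyl]-7-methyl-6,7-dihydrooxepin-2(3H)-one | C[C@@]1(OC(=O)CC=CC1)[C@@H](O[Si](C)(C)C)CCC(=C)C(=O)CC[C@](C)(O)CC1SCCCS1
F4 | step 15 | (7S)-3-(hydroxymethyl)-7-[(1S)-1-hydroxy-4-{(2R,5S)-5-methyl-5-(2-oxoethyl)oxolan-2-yl}pent-4-en-1-yl]-7-methyl-6,7-dihydrooxepin-2(5H)-one | C[C@@]1(OC(=O)C(CO)=CCC1)[C@@H](O)CCC(=C)[C@H]1CC[C@@](C)(CC=O)O1
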